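## Analysis of the target

Target 17 (C28H24O4) is an achiral macrocyclic bis(bibenzyl). Four benzene rings are joined into a 20-membered ring in the order ring A–O–ring B–CH2CH2–ring C–O–ring D–CH2CH2–ring A. Ring A is 1,2,4-trisubstituted: the ether oxygen to ring B sits at C1, a free hydroxyl at C2 and the bridge to ring D at C4, para to the ether oxygen. Ring B is a meta-phenylene and ring C a para-phenylene. Ring D is also 1,2,4-trisubstituted, with its hydroxyl at C1, the ether oxygen to ring C at C2 and the bridge at C4, para to the hydroxyl. There is no stereocentre, and in a ring this large with freely rotating phenylene units no stable atropisomer is expected, so nothing stereochemical has to be controlled. The sensitive functions are the two ortho-aryloxyphenols, which are electron-rich and oxidise easily as phenoxides, so both are unmasked late. The synthesis is hard for two reasons: a 20-membered ring must be closed against oligomerisation, and four oxygen substituents must be placed unsymmetrically on two halves that look alike. The strategy rests on ring A: its hydroxyl carbon C2 is ortho to its ether carbon C1, so a formyl group at C2 can activate a fluoride at C1 for displacement by the ring B phenoxide and can then be converted into the C2 hydroxyl by Baeyer–Villiger oxidation.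

## Retrosynthetic reasoning

**17 ⇒ 16 (O–CH3 of ring D).** The ring D hydroxyl is carried as a methyl ether from starting material 1 to the end. This leaves the ring B oxygen as the only phenoxide at the ring-closure stage. The forward step is a Lewis-acid demethylation that must spare the two diaryl ethers, which have no alkyl carbon to attack.

**16 ⇒ 14 (C2–O of ring A traced back to C2–CHO).** The ring A hydroxyl is derived from the formyl group of macrocyclic aldehyde 14, through aryl formate 15. This turns the hydroxyl position into a carbon substituent that can activate the neighbouring carbon. The forward step needs aryl migration rather than hydride migration in the peracid adduct, which the ortho aryloxy donor favours.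

**14 ⇒ 13 (O–C1 bond of ring A, the ring-closing disconnection).** The ring A–O–ring B ether is cut on the ring A side, giving open-chain fluoro aldehyde phenol 13. Ring B is meta-substituted and offers no position from which a carbonyl group could activate it, so ring A must be the electrophile and its C2 substituent the activator. Cutting here rather than at a bridge puts the ring closure on an oxygen nucleophile with irreversible loss of fluoride, without any metal. All carbon–carbon bonds are then already in place, and the risk of the route sits in this one step. The forward reaction must favour cyclisation over chain growth.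

**13 ⇒ 11 (functional-group changes, through 12).** Both CH2CH2 bridges are traced to CH=CH units, the ring B hydroxyl to a benzyl ether and the formyl group to a dioxolane. One hydrogenation and one mild acid treatment convert 11 into 13. The bridges thus become alkenes that olefination and arylation chemistry can build.

**11 ⇒ 7 + 10 (ring D C4–CH= bond).** A Heck disconnection separates aryl bromide 7 (rings B, C and D) from styrene 10 (ring A with the fluoride and masked formyl group). The cut is placed at ring D because its bromide comes directly from 1. This makes the route convergent.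

**10 ⇒ 9 ⇒ 8.** The vinyl group of 10 comes from the bromide of 9 by cross-coupling with a vinylboron reagent. The dioxolane of 9 comes from commercial aldehyde 8. The acetal must survive aqueous base, palladium and hydrogen.

**7 ⇒ 3 + 5 (C=C between rings B and C, through ylide 6).** A Wittig disconnection gives aldehyde 3 and phosphonium salt 5, which is made in one step from benzylic bromide 4. Alkene geometry does not matter because the alkene is hydrogenated.

**3 ⇒ 1 + 2 (O–C bond of ring C).** The ring C–O–ring D ether is formed intermolecularly from phenol 1 and fluoroarene 2. The formyl group of 2 is para to fluorine, activates the substitution, and then serves as the handle for the Wittig step.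

## Alternatives that were turned down

**Alternative 1: oxidative phenol coupling at the ring C–O–ring D ether.**
- Disconnection: the bond between the ring C oxygen and C2 of ring D.
- Forward key step: macrocycle A1 would arise from the open-chain bis(halophenol) A2. Tl(NO3)3 in methanol oxidises the 2,6-dibromophenol unit (ring D) of A2, the oxygen of its 2,6-dichlorophenol unit (ring C) adds to a bromine-bearing ortho carbon, and Zn in acetic acid reduces the bromodienone back to a phenol.
- For it: the ether forms at low temperature without any carbon activating group. Ring D emerges with its hydroxyl already ortho to the new ether, so that ring needs no unveiling step. On mildness of the ring closure and directness of the ring D pattern it is at least as strong as the chosen route.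
- Against it: four halogens must be installed to steer the oxidation and three removed afterwards, and ring A still needs demethylation. The ring A–O–ring B ether and both bridges must be built beforehand, as in the chosen route. The para-alkyl dibromophenol can also be trapped by methanol at C4 or lose a benzylic proton to a quinone methide, so the substrate does not guarantee the course of the oxidation. A stoichiometric thallium salt is a toxicity burden.
- Comparison: the chosen route uses one auxiliary carbon in place of four halogens, has a single possible site of ring closure, and needs no heavy-metal oxidant.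

**Alternative 2: twofold sulfone extrusion forming both bridges.**
- Disconnection: both CH2–CH2 bonds.
- Forward key step: flash vacuum pyrolysis of the 22-membered bis(dibenzyl sulfone) A4 expels SO2 twice, and the benzylic radical pairs recombine to give the target dimethyl ether A3.
- For it: the ring that precedes A4 is closed by thiolate alkylation, one of the most dependable macrocyclisations, and on that point it is stronger than a substitution that needs an activating group. Both diaryl ethers are made early and intermolecularly, no alkene hydrogenation is needed, and the only protecting groups are two methyl ethers removed together.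
- Against it: the target is unsymmetrical, so joining a half with two benzylic leaving groups to a half with two benzylic thiols can occur in two orientations and give regioisomeric rings. Avoiding this needs stepwise, differentiated sulfur bridges and more steps. A4 is heavy and non-volatile, so bringing it into the gas phase invites decomposition. Radical pairs can fail to recombine, and the method scales poorly. Oxidation, pyrolysis and a double demethylation follow the ring formation.
- Comparison: the chosen route offers ordinary solution chemistry, bridges from simple hydrogenation, and a ring closure with only one regiochemical outcome.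

**Alternative 3: macrocyclic Friedel–Crafts acylation on ring D.**
- Disconnection: the bond between C4 of ring D and the adjacent bridge carbon.
- Forward key step: the open-chain arylacetic acid A6, activated with (CF3CO)2O and H3PO4, acylates the C–H para to the methoxy group of ring D to give macrocyclic ketone A5. Removal of the carbonyl and double demethylation follow.
- For it: the ring closure uses a C–H bond, so ring D needs neither a leaving group nor an activating group. Both ethers can be made intermolecularly beforehand, and the closure loses only water. On atom economy of the ring closure it is stronger than the chosen route.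
- Against it: the acylating species faces four electron-rich rings. The C–H para to the aryloxy group of ring D (21-membered ring) and the C–H ortho to oxygen on ring C (16-membered ring) are plausible competing sites, as is intermolecular acylation. The strongly acidic medium works against slow high-dilution operation. An extra reduction is needed to delete the ketone.
- Comparison: the chosen route has one electrophilic carbon and one nucleophilic oxygen, so the site of closure is fixed by the substrate and not by relative arene reactivity.

Key step: step 8

Remark on the chemistry: 7 and 11 are carried as mixtures of alkene isomers, because step 7 saturates both alkenes; 4 is taken as a purchasable benzylic bromide.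

## Route

Step 1
Reactants: 1 5-bromo-2-methoxyphenol; 2 4-fluorobenzaldehyde
Product: 3 4-(5-bromo-2-methoxyphenoxy)benzaldehyde
Conditions: K2CO3, DMF, 130 °C
Reagents that add atoms: none
Why: SNAr (addition–elimination) of the phenoxide of 1 on 2, whose fluoride is activated by the para formyl group; the aryl bromide is inert without a metal catalyst, and the methoxy group already marks the future ring D hydroxyl.

Step 2
Reactants: 4 1-(benzyloxy)-3-(bromomethyl)benzene
Product: 5 {[3-(benzyloxy)phenyl]methyl}triphenylphosphonium bromide
Conditions: PPh3, toluene, reflux
Reagents that add atoms: triphenylphosphine, c1ccc(cc1)P(c1ccccc1)c1ccccc1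
Why: SN2 quaternisation of the phosphine by a primary benzylic bromide; the salt should precipitate from toluene.

Step 3
Reactants: 5 {[3-(benzyloxy)phenyl]methyl}triphenylphosphonium bromide; 3 4-(5-bromo-2-methoxyphenoxy)benzaldehyde
Product: 7 4-bromo-2-(4-{2-[3-(benzyloxy)phenyl]ethenyl}phenoxy)-1-methoxybenzene (E/Z mixture), via ylide 6 (not isolated)
Conditions: KOt-Bu, THF, 0 °C; then 3, 0 °C to rt
Reagents that add atoms: none
Why: Wittig olefination of an aromatic aldehyde with a semi-stabilised benzylic ylide; a mixture of alkene isomers is expected and acceptable because the alkene is hydrogenated in step 7, and the aryl bromide and ethers do not react with the base at this temperature.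

Step 4
Reactants: 8 5-bromo-2-fluorobenzaldehyde
Product: 9 2-(5-bromo-2-fluorophenyl)-1,3-dioxolane
Conditions: HOCH2CH2OH, TsOH·H2O (cat.), toluene, reflux (Dean–Stark)
Reagents that add atoms: ethane-1,2-diol, OCCO
Why: Acid-catalysed acetalisation driven by azeotropic removal of water; the dioxolane masks the formyl group through the boron, palladium and hydrogen chemistry of steps 5 to 7.

Step 5
Reactants: 9 2-(5-bromo-2-fluorophenyl)-1,3-dioxolane
Product: 10 2-(5-ethenyl-2-fluorophenyl)-1,3-dioxolane
Conditions: CH2=CHBpin, PdCl2(dppf) (cat.), K2CO3, 1,4-dioxane/H2O, 90 °C
Reagents that add atoms: vinylboronic acid pinacol ester, C=CB1OC(C)(C)C(C)(C)O1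
Why: Suzuki–Miyaura coupling of an aryl bromide with a vinylboronate; oxidative addition takes place at C–Br and not at C–F, and the acetal is stable to aqueous carbonate.

Step 6
Reactants: 7 4-bromo-2-(4-{2-[3-(benzyloxy)phenyl]ethenyl}phenoxy)-1-methoxybenzene; 10 2-(5-ethenyl-2-fluorophenyl)-1,3-dioxolane
Product: 11 2-{5-[(E)-2-{3-(4-{2-[3-(benzyloxy)phenyl]ethenyl}phenoxy)-4-methoxyphenyl}ethenyl]-2-fluorophenyl}-1,3-dioxolane
Conditions: Pd(OAc)2 (cat.), P(o-tol)3, Et3N, DMF, 110 °C
Reagents that add atoms: none
Why: Mizoroki–Heck reaction: oxidative addition of the aryl bromide of 7 to zerovalent palladium formed in situ, syn insertion of the terminal alkene of 10 at its unsubstituted carbon and syn β-hydride elimination should give the E-stilbene; the 1,2-disubstituted alkene already present in 7 inserts much more slowly than a terminal styrene.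

Step 7
Reactants: 11 2-{5-[(E)-2-{3-(4-{2-[3-(benzyloxy)phenyl]ethenyl}phenoxy)-4-methoxyphenyl}ethenyl]-2-fluorophenyl}-1,3-dioxolane
Product: 13 2-fluoro-5-{2-[3-(4-{2-(3-hydroxyphenyl)ethyl}phenoxy)-4-methoxyphenyl]ethyl}benzaldehyde, via hydrogenated acetal phenol 12 (not isolated)
Conditions: H2 (1 atm), Pd/C, EtOAc/EtOH, rt; filter; then 1 M HCl, THF, rt
Reagents that add atoms: water, O
Why: Heterogeneous catalytic hydrogenation saturates both stilbene double bonds and hydrogenolyses the benzyl ether, while the aryl fluoride, the diaryl ether and the acetal are inert under neutral conditions; dilute acid then hydrolyses the dioxolane and releases the activating formyl group.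

Step 8
Reactants: 13 2-fluoro-5-{2-[3-(4-{2-(3-hydroxyphenyl)ethyl}phenoxy)-4-methoxyphenyl]ethyl}benzaldehyde
Product: 14 macrocyclic aldehyde (20-membered ring A–O–ring B–CH2CH2–ring C–O–ring D–CH2CH2; formyl on ring A ortho to its ether oxygen; methoxy on ring D ortho to its ether oxygen)
Conditions: Cs2CO3, DMF, 100 °C, slow addition of 13 (final concentration about 0.002 M)
Reagents that add atoms: none
Why: Cs2CO3 deprotonates the single free phenol of 13 (ring B); the phenoxide adds to the fluorine-bearing C1 of ring A to give a Meisenheimer anion whose charge is delocalised onto the ortho formyl oxygen, and loss of fluoride restores the arene (SNAr, addition–elimination). The closest known reaction type is the macrocyclising SNAr etherification of phenoxides on fluoroarenes activated by an ortho formyl or nitro group, and step 1 is its intermolecular counterpart. The 20-membered ring closes end to end by O–C(aryl) bond formation, with the departing fluoride outside the new ring (exo mode at a trigonal carbon). No stereocentre is created. The selectivity required is cyclisation over chain growth; ring closure is unimolecular and oligomerisation bimolecular, so slow addition of 13 to the hot base keeps the stationary phenoxide concentration low and should favour the ring. Site selectivity is secured by the substrate: there is one activated C–F bond, one phenoxide (the ring D oxygen is capped as its methyl ether) and no enolisable hydrogen next to the aldehyde. The large cesium counter-ion gives a loosely paired, reactive phenoxide in DMF, and the saturated bridges let the chain fold without strain.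

Step 9
Reactants: 14 macrocyclic aldehyde
Product: 16 macrocyclic monophenol (hydroxyl on ring A ortho to its ether oxygen; ring D still a methyl ether), via aryl formate 15 (not isolated)
Conditions: mCPBA, CH2Cl2, 0 °C to rt; evaporate; then HCl (cat.), MeOH, rt
Reagents that add atoms: meta-chloroperbenzoic acid, OOC(=O)c1cccc(Cl)c1
Why: Baeyer–Villiger (Dakin-type) oxidation: the peracid adds to the aldehyde, and in the Criegee adduct the aryl group carrying the ortho aryloxy donor migrates to oxygen in preference to hydride, giving the aryl formate; acid-catalysed methanolysis then passes the formyl group to methanol and leaves the ring A phenol.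

Step 10
Reactants: 16 macrocyclic monophenol
Product: 17 target bis(bibenzyl) macrocycle (hydroxyls on ring A and ring D)
Conditions: BBr3, CH2Cl2, −78 °C to rt; then H2O
Reagents that add atoms: none
Why: Lewis-acid cleavage of an aryl methyl ether: boron coordinates the methoxy oxygen and bromide attacks the methyl carbon (SN2); the diaryl ethers offer no alkyl carbon for attack and survive, and hydrolysis of the aryl borates on work-up should give the target.

## Compound list

1 | 5-bromo-2-methoxyphenol | COc1ccc(Br)cc1O | starting material
2 | 4-fluorobenzaldehyde | O=Cc1ccc(F)cc1 | starting material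
3 | 4-(5-bromo-2-methoxyphenoxy)benzaldehyde | COc1ccc(Br)cc1Oc1ccc(C=O)cc1 | intermediate
4 | 1-(benzyloxy)-3-(bromomethyl)benzene | BrCc1cccc(OCc2ccccc2)c1 | starting material
5 | {[3-(benzyloxy)phenyl]methyl}triphenylphosphonium bromide | [Br-].c1ccc(cc1)[P+](Cc1cccc(OCc2ccccc2)c1)(c1ccccc1)c1ccccc1 | intermediate
6 | {[3-(benzyloxy)phenyl]methylidene}triphenylphosphorane (ylide) | c1ccc(cc1)P(=Cc1cccc(OCc2ccccc2)c1)(c1ccccc1)c1ccccc1 | intermediate (not isolated)
7 | 4-bromo-2-(4-{2-[3-(benzyloxy)phenyl]ethenyl}phenoxy)-1-methoxybenzene (E/Z mixture, alkene geometry left open) | COc1ccc(Br)cc1Oc1ccc(C=Cc2cccc(OCc3ccccc3)c2)cc1 | intermediate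
8 | 5-bromo-2-fluorobenzaldehyde | O=Cc1cc(Br)ccc1F | starting material
9 | 2-(5-bromo-2-fluorophenyl)-1,3-dioxolane | Fc1ccc(Br)cc1C1OCCO1 | intermediate
10 | 2-(5-ethenyl-2-fluorophenyl)-1,3-dioxolane | C=Cc1ccc(F)c(c1)C1OCCO1 | intermediate
11 | 2-{5-[(E)-2-{3-(4-{2-[3-(benzyloxy)phenyl]ethenyl}phenoxy)-4-methoxyphenyl}ethenyl]-2-fluorophenyl}-1,3-dioxolane (new alkene E; Wittig alkene E/Z) | COc1ccc(/C=C/c2ccc(F)c(c2)C2OCCO2)cc1Oc1ccc(C=Cc2cccc(OCc3ccccc3)c2)cc1 | intermediate
12 | 3-{2-[4-(5-{2-[3-(1,3-dioxolan-2-yl)-4-fluorophenyl]ethyl}-2-methoxyphenoxy)phenyl]ethyl}phenol | COc1ccc(CCc2ccc(F)c(c2)C2OCCO2)cc1Oc1ccc(CCc2cccc(O)c2)cc1 | intermediate (not isolated)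
13 | 2-fluoro-5-{2-[3-(4-{2-(3-hydroxyphenyl)ethyl}phenoxy)-4-methoxyphenyl]ethyl}benzaldehyde | O=Cc1cc(CCc2ccc(OC)c(Oc3ccc(CCc4cccc(O)c4)cc3)c2)ccc1F | intermediate
14 | macrocyclic aldehyde (formyl on ring A, methoxy on ring D) | O=Cc1cc2ccc1Oc1cccc(c1)CCc1ccc(cc1)Oc1cc(ccc1OC)CC2 | intermediate
15 | macrocyclic aryl formate (formyloxy on ring A, methoxy on ring D) | O=COc1cc2ccc1Oc1cccc(c1)CCc1ccc(cc1)Oc1cc(ccc1OC)CC2 | intermediate (not isolated)
16 | macrocyclic monophenol (hydroxyl on ring A, methoxy on ring D) | Oc1cc2ccc1Oc1cccc(c1)CCc1ccc(cc1)Oc1cc(ccc1OC)CC2 | intermediate
17 | target bis(bibenzyl) macrocycle (hydroxyls on rings A and D) | Oc1cc2ccc1Oc1cccc(c1)CCc1ccc(cc1)Oc1cc(ccc1O)CC2 | target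

## Step count and risk

Total: 10 steps; steps 3, 7 and 9 are two-stage operations with an intermediate that is not isolated. Longest linear sequence: 7 steps (steps 1, 3, 6, 7, 8, 9, 10; the branches through steps 2 and 4–5 are equally long).

**Step 8 (key step).**
- Risk: chain growth by intermolecular substitution, giving dimers and oligomers. A formyl group is only a moderate activator, so ring closure needs heat and long reaction times, during which bimolecular substitution can compete. Amine released by slow breakdown of the amide solvent can also attack the C–F bond; DMSO is the substitute solvent if this is seen.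
- Fallback (sets out from 7 and 10, returns at 14): make the ring A–O–ring B ether intermolecularly and close the ring by carbon–carbon bond formation. Selective debenzylation of 7 with BCl3 and pentamethylbenzene at −78 °C would give 3-{2-[4-(5-bromo-2-methoxyphenoxy)phenyl]ethenyl}phenol F1. Acid hydrolysis of 10 would give 5-ethenyl-2-fluorobenzaldehyde F2. K2CO3 in DMF should join the two by intermolecular SNAr to 2-(3-{2-[4-(5-bromo-2-methoxyphenoxy)phenyl]ethenyl}phenoxy)-5-ethenylbenzaldehyde F3. An intramolecular Heck reaction at high dilution (Pd(OAc)2, P(o-tol)3, Et3N, DMF) would close the 20-membered ring as the macrocyclic bis(stilbene) aldehyde F4. Hydrogenation of both alkenes over Pd/C poisoned with diphenyl sulfide, which spares aromatic aldehydes, comes back to the route at 14.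

**Step 6.**
- Risk: slow oxidative addition into the electron-rich aryl bromide, with catalyst decay to palladium black. Minor pathways are insertion into the internal alkene of 7 and arylation at the substituted carbon of the styrene.
- Fallback (sets out from 10 and 7, returns at 12): form the bridge as a saturated chain by B-alkyl Suzuki–Miyaura coupling. Anti-Markovnikov hydroboration of 10 with 9-borabicyclo[3.3.1]nonane would give 9-{2-[3-(1,3-dioxolan-2-yl)-4-fluorophenyl]ethyl}-9-borabicyclo[3.3.1]nonane F5. Coupling with 7 (PdCl2(dppf), K3PO4, THF/H2O) would give 2-{5-[2-{3-(4-{2-[3-(benzyloxy)phenyl]ethenyl}phenoxy)-4-methoxyphenyl}ethyl]-2-fluorophenyl}-1,3-dioxolane F6. Hydrogenation of F6 under the first-stage conditions of step 7 rejoins the route at 12.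

**Step 7.**
- Risk: premature loss of the acetal on acidic sites of the catalyst, followed by reduction of the freed aldehyde. Incomplete hydrogenolysis of the benzyl ether is the second concern. A little solid NaHCO3 in the hydrogenation is the first remedy.
- Fallback (sets out from 11, returns at 13): separate alkene reduction from debenzylation and avoid hydrogen on a metal altogether. Diimide generated from tosylhydrazide and NaOAc in refluxing aqueous DME would saturate both alkenes without touching acetal, benzyl ether or C–F, giving 2-{5-[2-{3-(4-{2-[3-(benzyloxy)phenyl]ethyl}phenoxy)-4-methoxyphenyl}ethyl]-2-fluorophenyl}-1,3-dioxolane F7. BCl3 with pentamethylbenzene at −78 °C then cleaves the benzyl ether while sparing the methyl ether, and aqueous acid work-up hydrolyses the acetal, arriving at 13.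

**Step 9.**
- Risk: hydride migration instead of aryl migration in the peracid adduct, which would lead to the carboxylic acid. An aryloxy group is a weaker donor than an alkoxy group, so the preference for aryl migration is smaller.
- Fallback (sets out from 14, returns at 16): remove the competing hydride. Addition of MeMgBr to 14 would give the racemic macrocyclic 1-arylethanol F8. Oxidation with MnO2 would give the macrocyclic aryl methyl ketone F9. Baeyer–Villiger oxidation of F9 with mCPBA, where aryl competes only with the poorly migrating methyl group, would give the macrocyclic aryl acetate F10. Methanolysis of F10 returns to 16.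

## Further compounds

F1 | step 8 | 3-{2-[4-(5-bromo-2-methoxyphenoxy)phenyl]ethenyl}phenol (E/Z mixture) | COc1ccc(Br)cc1Oc1ccc(C=Cc2cccc(O)c2)cc1
F2 | step 8 | 5-ethenyl-2-fluorobenzaldehyde | C=Cc1ccc(F)c(C=O)c1
F3 | step 8 | 2-(3-{2-[4-(5-bromo-2-methoxyphenoxy)phenyl]ethenyl}phenoxy)-5-ethenylbenzaldehyde (E/Z mixture) | COc1ccc(Br)cc1Oc1ccc(C=Cc2cccc(Oc3ccc(C=C)cc3C=O)c2)cc1
F4 | step 8 | macrocyclic bis(stilbene) aldehyde (both bridges CH=CH, formyl on ring A, methoxy on ring D) | O=Cc1cc2ccc1Oc1cccc(c1)C=Cc1ccc(cc1)Oc1cc(ccc1OC)C=C2
F5 | step 6 | 9-{2-[3-(1,3-dioxolan-2-yl)-4-fluorophenyl]ethyl}-9-borabicyclo[3.3.1]nonane | Fc1ccc(CCB2C3CCCC2CCC3)cc1C1OCCO1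
F6 | step 6 | 2-{5-[2-{3-(4-{2-[3-(benzyloxy)phenyl]ethenyl}phenoxy)-4-methoxyphenyl}ethyl]-2-fluorophenyl}-1,3-dioxolane (E/Z mixture) | COc1ccc(CCc2ccc(F)c(c2)C2OCCO2)cc1Oc1ccc(C=Cc2cccc(OCc3ccccc3)c2)cc1
F7 | step 7 | 2-{5-[2-{3-(4-{2-[3-(benzyloxy)phenyl]ethyl}phenoxy)-4-methoxyphenyl}ethyl]-2-fluorophenyl}-1,3-dioxolane | COc1ccc(CCc2ccc(F)c(c2)C2OCCO2)cc1Oc1ccc(CCc2cccc(OCc3ccccc3)c2)cc1
F8 | step 9 | macrocyclic 1-arylethanol (CH(OH)CH3 on ring A in place of formyl, racemic) | CC(O)c1cc2ccc1Oc1cccc(c1)CCc1ccc(cc1)Oc1cc(ccc1OC)CC2
F9 | step 9 | macrocyclic aryl methyl ketone (acetyl on ring A) | CC(=O)c1cc2ccc1Oc1cccc(c1)CCc1ccc(cc1)Oc1cc(ccc1OC)CC2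
F10 | step 9 | macrocyclic aryl acetate (acetoxy on ring A) | CC(=O)Oc1cc2ccc1Oc1cccc(c1)CCc1ccc(cc1)Oc1cc(ccc1OC)CC2
A1 | alternative 1 | trihalogenated macrocyclic diaryl ether (ring A methyl ether, two chlorines on ring C, one bromine and free hydroxyl on ring D) | COc1cc2ccc1Oc1cccc(c1)CCc1cc(Cl)c(c(Cl)c1)Oc1cc(cc(Br)c1O)CC2
A2 | alternative 1 | open-chain bis(halophenol) (2,6-dibromophenol ring D, 2,6-dichlorophenol ring C) | COc1cc(CCc2cc(Br)c(O)c(Br)c2)ccc1Oc1cccc(CCc2cc(Cl)c(O)c(Cl)c2)c1
A3 | alternative 2 | target dimethyl ether | COc1cc2ccc1Oc1cccc(c1)CCc1ccc(cc1)Oc1cc(ccc1OC)CC2
A4 | alternative 2 | 22-membered bis(dibenzyl sulfone) | COc1cc2ccc1Oc1cccc(c1)CS(=O)(=O)Cc1ccc(cc1)Oc1cc(ccc1OC)CS(=O)(=O)C2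
A5 | alternative 3 | macrocyclic ketone (carbonyl on ring D), dimethyl ether | COc1cc2ccc1Oc1cccc(c1)CCc1ccc(cc1)Oc1cc(ccc1OC)C(=O)C2
A6 | alternative 3 | open-chain ring A arylacetic acid | COc1cc(CC(=O)O)ccc1Oc1cccc(CCc2ccc(Oc3ccccc3OC)cc2)c1
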